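## Analysis of the target

Cespitularin K (28) is a tricyclic diketone in which ring A, a gem-dimethylcyclohexene, shares its tetrasubstituted double bond with ring B, a cyclopent-4-ene-1,3-dione. Ring C, a twelve-membered carbocycle, runs from the CH carbon of ring A (the one next to the CMe2 carbon) to the CH carbon of ring B, so the enedione alkene sits at a bridgehead of a bicyclo[9.3.1] frame whose one-carbon bridge is CMe2. Ring C carries an E-trisubstituted alkene bonded directly to the ring B CH, an allylic acetoxy carbon and an exocyclic methylene group. There are three stereocentres: the ring A CH (R) and the acetoxy carbon (S), which stand in a 1,6-relationship across ring C and cannot equilibrate, and the ring B CH (S), which lies between two ketones and a vinyl group and must be treated as labile. The sensitive groups are the acetate, vinylogously β to the acidic ring B CH and so prone to base-induced 1,4-elimination, the enedione, a Michael acceptor, and the skipped alkenyl-dione, which can slip into conjugation; the three isolated alkenes also rule out hydrogenation and strong electrophilic oxidants. The difficulty is the macrocycle that ends on a bridgehead enedione next to a quaternary carbon, together with the remote relationship between the ring A CH and the acetoxy carbon. The strategy rests on the ring A carbons CH2–C=C–CMe2, whose C=C is the ring B alkene: they are the retron of a diene made of a methylene and an isopropylidene group on adjacent ring B carbons, and the remaining CH2–CH pair of ring A is a vinyl group at the end of the ring C chain. This is the pattern of a type 2 intramolecular Diels–Alder adduct.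

## Retrosynthetic reasoning

**28 ⇒ 26 (through 27).** The two σ-bonds of ring A that are not part of ring B are cut: CH2–CH2 and CH–CMe2. No other cut opens ring A and ring C together, and it leaves a monocyclic ring B with one open chain. The diene 27 that results is too reactive to store, so it is masked as the 3-sulfolene 26. In the forward direction the sulfonyl bridge must leave, the two methylene termini must pair, and the chain must fold so that the acetoxy carbon dictates the ring A CH. The new alkene is already the enedione, so nothing follows the cycloaddition.

**26 ⇒ 24 ⇒ 23.** The two S–O bonds and the acetyl C–O bond are removed. Sulfur is oxidised last because in 26 the CH2 between the sulfonyl group and the enedione is vinylogously acidic, and base would open the ring by expelling sulfinate. As a sulfide the same ring tolerates the basic steps. The acetate is added only after ring B exists, since the step that makes ring B uses an alkoxide.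

**23 ⇒ 21.** The ring B bond between the CH carbon and the carbonyl on the CH2 side is cut, and that carbonyl is tied back to the other ketone oxygen as an enol lactone. Direct C-alkenylation of a cyclopent-4-ene-1,3-dione is not dependable, and the usual vinylogous-ester cross-coupling is closed because the enol ether would be a cyclopentadienone. The oxygen-to-carbon ring switch ends in the stabilised dione enolate, which pulls it forward.

**21 ⇒ 20 ⇒ 19 ⇒ 7 + 18.** The lactone C–O bond is cut (5-exo addition of the acid to the alkyne), then the sp2–sp bond (alkynylation of vinyl triflate 7). The two alkyne carbons of 18 become the carbonyl next to CMe2 and the ring B CH. Because the dione is symmetric about its CH, it does not matter which carbonyl comes from the ester. The step is convergent and joins two fragments of similar size.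

**7 ⇒ 5 ⇒ 3 ⇒ 1 + 2.** The enol triflate comes from β-keto ester 5 through its potassium enolate 6. Ring closure of 3 by ester condensation can go only one way, because only one ester has α-hydrogens; it delivers 5 by way of the sodium enolate 4. The C–S bond joins two commercial esters and brings in the gem-dimethyl carbon.

**18 ⇒ 16 + 14; 16 ⇐ 15; 14 ⇐ 10 + 11; 10 ⇐ 8 + 9.** The carbinol C–CH2 bond is cut. One reagent-controlled allylation sets the only stereocentre that is carried through the route, and delivers the exocyclic methylene and the terminal vinyl group in one piece. Aldehyde 16 keeps the E-enyne of commercial 15. Boronate 14 is assembled by a one-carbon homologation of the alkenyl metal derived from 10.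

## Alternatives that were turned down

**Alternative 1:** Ring B is disconnected at the bond between the CH carbon and the carbonyl next to CMe2. The substrate is the ring-A-fused 4-hydroxycyclobutenone A2, which carries an alkenyl epoxide on its carbinol carbon. In the forward step Pd(PPh3)4, a zerovalent palladium complex, ionises the vinyl epoxide and the acyl carbon shifts to the allyl terminus. The four-membered ring grows to the dione, and the seco carbinol A1 appears with its E-alkene and free hydroxyl.
- For: three features are made at once, and the carbinol configuration comes from the epoxide. The ring A CH is installed early and independently. On that point the route is stronger than the chosen one, which relies on a late substrate-controlled cycloaddition.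
- Against: 4-alkenyl-4-hydroxycyclobutenones open thermally to vinylketenes and close to six-membered rings. Acyl and vinyl migration compete. The fused cyclobutenone needs its own multistep construction. Ring C is still open in A1 and must be closed by a separate cross-coupling in the presence of an acidic dione.
- Comparison: the chosen route offers in place of the early ring A stereocentre a single step that closes ring A and ring C together, from a precursor made by routine reactions.

**Alternative 2:** Ring C is disconnected at the C–CH2 and O–CH bonds of an isoxazoline. Nitro triene A4 is dehydrated to nitrile oxide A5, which adds across the terminal alkene of the side-chain triene to give the macrocyclic isoxazoline A3.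
- For: intramolecular nitrile oxide cycloaddition is a mild and regiochemically reliable way to close large rings. As a macrocyclisation it is more dependable than the cycloaddition chosen here.
- Against: the oxygen-bearing stereocentre is formed under remote control by the ring A CH alone. The inner alkenes of the triene are competing dipolarophiles. After A3 the route still needs N–O cleavage beside a reducible dienyl enol lactone, methylenation of a β-hydroxy ketone, acetylation and the lactone-to-dione switch.
- Comparison: the chosen strategy sets the carbinol by reagent control before the macrocycle exists and ends at 28 with the ring-forming step.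

**Alternative 3:** Ring B is disconnected at the bond between the CH carbon and the carbonyl remote from CMe2. The substrate is the macrocyclic ylidenebutenolide A7. Alkoxide opens the lactone and the former ylidene carbon closes onto the new ester, giving the silyl ether A6 of deacetyl cespitularin K.
- For: this oxygen-to-carbon ring switch is a proven entry to 2-substituted cyclopent-4-ene-1,3-diones, and the chosen route uses the same reaction on the open-chain compound 21. Ring size is unchanged, and the ring A CH can again be fixed early.
- Against: the risk moves to A7, a twelve-membered ring holding a Z-ylidene and an E-alkene in conjugation, which needs its own macrocyclisation. The Claisen closure must then occur across that ring, with a silyloxy group vinylogously β to the dienolate. Desilylation and acetylation follow.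
- Comparison: the chosen route performs the ring switch where it is unstrained and lets one pericyclic step replace the separate macrocyclisation.

Key step: step 14

Assumption: the ring B CH is configurationally labile; in 23–27 it is drawn as the epimer that maps onto 28, and the natural (S) epimer of 28 is taken to be the thermodynamically preferred one.

Assumption: 15 is used as the pure E isomer.

## Route

Step 1
Reactants: 1 methyl 3-sulfanylpropanoate; 2 methyl 2-bromo-2-methylpropanoate
Product: 3 methyl 2-[(3-methoxy-3-oxopropyl)sulfanyl]-2-methylpropanoate
Conditions: K2CO3, DMF, 0 °C → rt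
Reagents that add atoms: none
Why: S-alkylation of a thiolate by a tertiary α-bromo ester, a substitution that the adjacent carbonyl makes facile; it installs the future CMe2 carbon at the outset.

Step 2
Reactants: 3 methyl 2-[(3-methoxy-3-oxopropyl)sulfanyl]-2-methylpropanoate
Product: 5 methyl 5,5-dimethyl-4-oxothiolane-3-carboxylate, via sodium enolate 4 (not isolated)
Conditions: NaOMe, THF, 0 °C → rt; then AcOH
Reagents that add atoms: none
Why: Dieckmann condensation; only the propanoate arm has α-hydrogens, so one regioisomer can form, and deprotonation to 4 drives the equilibrium before the acid quench releases the keto ester for purification.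

Step 3
Reactants: 5 methyl 5,5-dimethyl-4-oxothiolane-3-carboxylate
Product: 7 methyl 5,5-dimethyl-4-{[(trifluoromethyl)sulfonyl]oxy}-2,5-dihydrothiophene-3-carboxylate, via potassium enolate 6 (not isolated)
Conditions: KH, THF, 0 °C; then PhNTf2, 0 °C → rt; cold 1 M HCl work-up
Reagents that add atoms: N-phenylbis(trifluoromethanesulfonimide), O=S(=O)(N(c1ccccc1)S(=O)(=O)C(F)(F)F)C(F)(F)F
Why: O-sulfonylation of a β-keto ester enolate (enol triflate formation); KH deprotonates irreversibly and the loosely paired potassium enolate 6 reacts at oxygen, the triflimide is chosen over the anhydride to spare the thioether, and the new C=C is the future ring A/ring B fusion bond.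

Step 4
Reactants: 8 2,3-dibromoprop-1-ene; 9 allylmagnesium bromide
Product: 10 2-bromohexa-1,5-diene
Conditions: Et2O, 0 °C → rt
Reagents that add atoms: none
Why: Allyl–allyl coupling by substitution of the allylic bromide; direct and allylic-transposed attack give the same diene, and the vinylic bromide is inert.

Step 5
Reactants: 10 2-bromohexa-1,5-diene; 11 2-(chloromethyl)-4,4,5,5-tetramethyl-1,3,2-dioxaborolane
Product: 14 4,4,5,5-tetramethyl-2-(2-methylidenehex-5-en-1-yl)-1,3,2-dioxaborolane, via dienylmagnesium bromide 12 (not isolated), via chloromethyl borate 13 (not isolated)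
Conditions: Mg, THF, 40 °C; then 11, −78 °C → rt
Reagents that add atoms: none
Why: Matteson homologation; the alkenyl Grignard reagent adds to boron and 1,2-migration with loss of chloride gives the allylboronate, whose 1,3-boron shift is degenerate.

Step 6
Reactants: 15 (2E)-3-methylpent-2-en-4-yn-1-ol
Product: 16 (2E)-3-methylpent-2-en-4-ynal
Conditions: MnO2, CH2Cl2, rt; filtered solution used directly
Reagents that add atoms: none
Why: Allylic alcohol oxidation with MnO2 under neutral conditions, which keeps the E-alkene and the terminal alkyne; the volatile aldehyde is not concentrated to dryness.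

Step 7
Reactants: 16 (2E)-3-methylpent-2-en-4-ynal; 14 4,4,5,5-tetramethyl-2-(2-methylidenehex-5-en-1-yl)-1,3,2-dioxaborolane
Product: 18 (3E,5S)-3-methyl-7-methylideneundeca-3,10-dien-1-yn-5-ol, via pinacol borate ester 17 (not isolated)
Conditions: (S)-3,3'-bis(2,4,6-triisopropylphenyl)-1,1'-binaphthyl-2,2'-diyl hydrogen phosphate (5 mol%), 4 Å MS, PhMe, −30 °C; aqueous work-up
Reagents that add atoms: none
Why: Chiral phosphoric acid-catalysed allylboration through a chair-like six-membered transition state with allyl transposition; the (S)-acid is expected to direct attack to the Si face of the enal and so set the 5S centre, the sense to be confirmed by MTPA ester analysis of 18.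

Step 8
Reactants: 7 methyl 5,5-dimethyl-4-{[(trifluoromethyl)sulfonyl]oxy}-2,5-dihydrothiophene-3-carboxylate; 18 (3E,5S)-3-methyl-7-methylideneundeca-3,10-dien-1-yn-5-ol
Product: 19 methyl 4-[(3E,5S)-5-hydroxy-3-methyl-7-methylideneundeca-3,10-dien-1-yn-1-yl]-5,5-dimethyl-2,5-dihydrothiophene-3-carboxylate
Conditions: Pd(PPh3)2Cl2 (5 mol%), CuI (10 mol%), Et3N, DMF, rt
Reagents that add atoms: none
Why: Sonogashira coupling of a carbonyl-activated vinyl triflate; the tertiary amine cannot displace the triflate, and the free alcohol and the thioether are tolerated.

Step 9
Reactants: 19 methyl 4-[(3E,5S)-5-hydroxy-3-methyl-7-methylideneundeca-3,10-dien-1-yn-1-yl]-5,5-dimethyl-2,5-dihydrothiophene-3-carboxylate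
Product: 20 4-[(3E,5S)-5-hydroxy-3-methyl-7-methylideneundeca-3,10-dien-1-yn-1-yl]-5,5-dimethyl-2,5-dihydrothiophene-3-carboxylic acid
Conditions: LiOH·H2O, THF/MeOH/H2O, rt; then 0.5 M HCl, 0 °C
Reagents that add atoms: lithium hydroxide, [Li+].[OH-]
Why: Saponification of the methyl ester; the ring holds the carboxyl group cis to the alkyne, as the lactonisation requires.

Step 10
Reactants: 20 4-[(3E,5S)-5-hydroxy-3-methyl-7-methylideneundeca-3,10-dien-1-yn-1-yl]-5,5-dimethyl-2,5-dihydrothiophene-3-carboxylic acid
Product: 21 (3Z)-3-[(2E,4S)-4-hydroxy-2-methyl-6-methylidenedeca-2,9-dien-1-ylidene]-4,4-dimethyl-4,6-dihydro-1H,3H-thieno[3,4-c]furan-1-one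
Conditions: Ag2CO3 (20 mol%), DMF, rt, dark
Reagents that add atoms: none
Why: Silver-catalysed 5-exo-dig lactonisation of a (Z)-2-en-4-ynoic acid by anti addition of carboxylate to the activated alkyne, which gives the Z-ylidenebutenolide and puts oxygen on the alkyne carbon next to the ring; the loading is raised because the thioether competes for monovalent silver, and the E-alkene keeps the hydroxyl out of reach of the alkyne.

Step 11
Reactants: 21 (3Z)-3-[(2E,4S)-4-hydroxy-2-methyl-6-methylidenedeca-2,9-dien-1-ylidene]-4,4-dimethyl-4,6-dihydro-1H,3H-thieno[3,4-c]furan-1-one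
Product: 23 5-[(2E,4S)-4-hydroxy-6-methylidenedeca-2,9-dien-2-yl]-1,1-dimethyl-1H-cyclopenta[c]thiophene-4,6(3H,5H)-dione, via seco keto ester dienolate 22 (not isolated)
Conditions: NaOMe, MeOH, 0 °C → rt; then 1 M HCl, 0 °C
Reagents that add atoms: none
Why: Alkoxide-induced ylidenebutenolide-to-cyclopentenedione rearrangement; methoxide opens the enol lactone to 22, whose α-carbon closes ring B by intramolecular Claisen acylation (5-exo-trig), and the dione enolate is the thermodynamic sink. The cold acid quench protonates at the ring carbon, the E-alkene is the more stable geometry, and the free hydroxyl is a poor leaving group for vinylogous elimination.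

Step 12
Reactants: 23 5-[(2E,4S)-4-hydroxy-6-methylidenedeca-2,9-dien-2-yl]-1,1-dimethyl-1H-cyclopenta[c]thiophene-4,6(3H,5H)-dione
Product: 24 (2E,4S)-2-(1,1-dimethyl-4,6-dioxo-3,4,5,6-tetrahydro-1H-cyclopenta[c]thiophen-5-yl)-6-methylidenedeca-2,9-dien-4-yl acetate
Conditions: Ac2O, pyridine, CH2Cl2, 0 °C; cold dilute HCl work-up
Reagents that add atoms: acetic anhydride, CC(=O)OC(C)=O
Why: Acylation of the secondary alcohol; the dione stays in the diketo form because its enol would be a cyclopentadienone, so acylation on ring B is unfavourable and reversible. Short cold exposure to the weak base limits 1,4-elimination, and the sulfide stage is chosen because it is not base-labile.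

Step 13
Reactants: 24 (2E,4S)-2-(1,1-dimethyl-4,6-dioxo-3,4,5,6-tetrahydro-1H-cyclopenta[c]thiophen-5-yl)-6-methylidenedeca-2,9-dien-4-yl acetate
Product: 26 (2E,4S)-2-(1,1-dimethyl-2,2-dioxido-4,6-dioxo-3,4,5,6-tetrahydro-1H-cyclopenta[c]thiophen-5-yl)-6-methylidenedeca-2,9-dien-4-yl acetate, via sulfoxide 25 (not isolated)
Conditions: (NH4)6Mo7O24·4H2O (10 mol%), 30% H2O2, EtOH, 0 °C → rt
Reagents that add atoms: hydrogen peroxide, OO
Why: Molybdate-catalysed oxidation of a sulfide to the sulfone through the sulfoxide; the molybdenum peroxo species formed from (NH4)6Mo7O24 and H2O2 prefers sulfur to unactivated and electron-poor alkenes, and the faintly acidic medium spares the acetate and the dione. No base is used once the sulfone is in place.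

Step 14
Reactants: 26 (2E,4S)-2-(1,1-dimethyl-2,2-dioxido-4,6-dioxo-3,4,5,6-tetrahydro-1H-cyclopenta[c]thiophen-5-yl)-6-methylidenedeca-2,9-dien-4-yl acetate
Product: 28 cespitularin K, via methylene isopropylidene diene 27 (not isolated)
Conditions: o-xylene (0.5 mM), 2,6-di-tert-butyl-4-methylphenol, Ar sweep, slow addition at 144 °C; then silica gel
Reagents that add atoms: none
Why: Cheletropic loss of SO2 from the 3-sulfolene releases diene 27, locked s-cis by ring B, and 27 adds its terminal vinyl group in an intramolecular [4+2] cycloaddition. The closest known reaction types are sulfolene-unmasked intramolecular Diels–Alder reactions and type 2 intramolecular Diels–Alder closures to bridgehead alkenes with a gem-dimethyl one-carbon bridge. Ring A closes as the six-membered cycloadduct that holds both new σ-bonds (CH2–CH2 and CH–CMe2), and ring C closes as the twelve-membered bridge of the type 2 mode when the CH–CMe2 bond forms. The new alkene is the enedione C=C, so the oxidation level is final. The ring A CH is controlled by the (S)-acetoxy carbon: the ring B CH epimerises, so either diene face is open, and the folded transition state with the acetoxy group pseudo-equatorial on the forming macrocycle should lead to the R centre. The tether cannot fix the regiochemistry, because the ring B CH is equidistant from both inner diene carbons; it should come from asynchronous bonding in which the two unhindered CH2 termini join first, in the sense of a conjugate addition, and the CH–CMe2 bond closes last. The 1,1-disubstituted alkene cannot compete, since its short tether contains the E-alkene. Dilution and slow addition suppress dimerisation, the temperature is held at the extrusion threshold to limit the unimolecular 1,5-hydrogen shift, and the ring B CH settles to the more stable epimer on silica.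

## Compound list

1 | methyl 3-sulfanylpropanoate | COC(=O)CCS | starting material
2 | methyl 2-bromo-2-methylpropanoate | COC(=O)C(C)(C)Br | starting material
3 | methyl 2-[(3-methoxy-3-oxopropyl)sulfanyl]-2-methylpropanoate | COC(=O)CCSC(C)(C)C(=O)OC | intermediate
4 | sodium 4-(methoxycarbonyl)-2,2-dimethyl-2,5-dihydrothiophen-3-olate (sodium enolate of 5) | COC(=O)C1=C([O-])C(C)(C)SC1.[Na+] | intermediate
5 | methyl 5,5-dimethyl-4-oxothiolane-3-carboxylate | COC(=O)C1CSC(C)(C)C1=O | intermediate
6 | potassium 4-(methoxycarbonyl)-2,2-dimethyl-2,5-dihydrothiophen-3-olate (potassium enolate of 5) | COC(=O)C1=C([O-])C(C)(C)SC1.[K+] | intermediate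
7 | methyl 5,5-dimethyl-4-{[(trifluoromethyl)sulfonyl]oxy}-2,5-dihydrothiophene-3-carboxylate | COC(=O)C1=C(OS(=O)(=O)C(F)(F)F)C(C)(C)SC1 | intermediate
8 | 2,3-dibromoprop-1-ene | C=C(Br)CBr | starting material
9 | allylmagnesium bromide | C=CC[Mg]Br | starting material
10 | 2-bromohexa-1,5-diene | C=CCCC(Br)=C | intermediate
11 | 2-(chloromethyl)-4,4,5,5-tetramethyl-1,3,2-dioxaborolane | ClCB1OC(C)(C)C(C)(C)O1 | starting material
12 | hexa-1,5-dien-2-ylmagnesium bromide | C=CCCC(=C)[Mg]Br | intermediate
13 | bromomagnesium (chloromethyl)(hexa-1,5-dien-2-yl)(pinacolato)borate | C=CCCC(=C)[B-]1(CCl)OC(C)(C)C(C)(C)O1.[Mg+]Br | intermediate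
14 | 4,4,5,5-tetramethyl-2-(2-methylidenehex-5-en-1-yl)-1,3,2-dioxaborolane | C=CCCC(=C)CB1OC(C)(C)C(C)(C)O1 | intermediate
15 | (2E)-3-methylpent-2-en-4-yn-1-ol | C#C/C(C)=C/CO | starting material
16 | (2E)-3-methylpent-2-en-4-ynal | C#C/C(C)=C/C=O | intermediate
17 | 4,4,5,5-tetramethyl-2-{[(3E,5S)-3-methyl-7-methylideneundeca-3,10-dien-1-yn-5-yl]oxy}-1,3,2-dioxaborolane | C#C/C(C)=C/[C@@H](OB1OC(C)(C)C(C)(C)O1)CC(=C)CCC=C | intermediate
18 | (3E,5S)-3-methyl-7-methylideneundeca-3,10-dien-1-yn-5-ol | C#C/C(C)=C/[C@@H](O)CC(=C)CCC=C | intermediate
19 | methyl 4-[(3E,5S)-5-hydroxy-3-methyl-7-methylideneundeca-3,10-dien-1-yn-1-yl]-5,5-dimethyl-2,5-dihydrothiophene-3-carboxylate | COC(=O)C1=C(C#C/C(C)=C/[C@@H](O)CC(=C)CCC=C)C(C)(C)SC1 | intermediate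
20 | 4-[(3E,5S)-5-hydroxy-3-methyl-7-methylideneundeca-3,10-dien-1-yn-1-yl]-5,5-dimethyl-2,5-dihydrothiophene-3-carboxylic acid | OC(=O)C1=C(C#C/C(C)=C/[C@@H](O)CC(=C)CCC=C)C(C)(C)SC1 | intermediate
21 | (3Z)-3-[(2E,4S)-4-hydroxy-2-methyl-6-methylidenedeca-2,9-dien-1-ylidene]-4,4-dimethyl-4,6-dihydro-1H,3H-thieno[3,4-c]furan-1-one | O=C1O/C(=C\C(C)=C\[C@@H](O)CC(=C)CCC=C)C2=C1CSC2(C)C | intermediate
22 | sodium dienolate of methyl 4-[(3E,5S)-5-hydroxy-3-methyl-7-methylideneundeca-3,10-dienoyl]-5,5-dimethyl-2,5-dihydrothiophene-3-carboxylate | [Na+].[O-]/C(=C\C(C)=C\[C@@H](O)CC(=C)CCC=C)C1=C(C(=O)OC)CSC1(C)C | intermediate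
23 | 5-[(2E,4S)-4-hydroxy-6-methylidenedeca-2,9-dien-2-yl]-1,1-dimethyl-1H-cyclopenta[c]thiophene-4,6(3H,5H)-dione (labile ring B CH drawn as the epimer that maps onto 28) | C=CCCC(=C)C[C@H](O)/C=C(C)/[C@H]1C(=O)C2=C(C1=O)C(C)(C)SC2 | intermediate
24 | (2E,4S)-2-(1,1-dimethyl-4,6-dioxo-3,4,5,6-tetrahydro-1H-cyclopenta[c]thiophen-5-yl)-6-methylidenedeca-2,9-dien-4-yl acetate | C=CCCC(=C)C[C@H](OC(C)=O)/C=C(C)/[C@H]1C(=O)C2=C(C1=O)C(C)(C)SC2 | intermediate
25 | S-oxide of 24 (both sulfur epimers) | C=CCCC(=C)C[C@H](OC(C)=O)/C=C(C)/[C@H]1C(=O)C2=C(C1=O)C(C)(C)S(=O)C2 | intermediate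
26 | S,S-dioxide of 24, the sulfolene-masked dienyl dione (2E,4S)-2-(1,1-dimethyl-2,2-dioxido-4,6-dioxo-3,4,5,6-tetrahydro-1H-cyclopenta[c]thiophen-5-yl)-6-methylidenedeca-2,9-dien-4-yl acetate | C=CCCC(=C)C[C@H](OC(C)=O)/C=C(C)/[C@H]1C(=O)C2=C(C1=O)C(C)(C)S(=O)(=O)C2 | intermediate
27 | (2E,4S)-6-methylidene-2-[3-methylidene-2,5-dioxo-4-(propan-2-ylidene)cyclopentyl]deca-2,9-dien-4-yl acetate | C=CCCC(=C)C[C@H](OC(C)=O)/C=C(C)/[C@H]1C(=O)C(=C)C(=C(C)C)C1=O | intermediate
28 | cespitularin K (ring A CH R, ring B CH S, acetoxy carbon S, E-alkene) | C=C1CC[C@@H]2CCC3=C(C(=O)[C@H](C3=O)/C(C)=C/[C@@H](OC(C)=O)C1)C2(C)C | target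

## Step count and least certain steps

Total step count: 14. Longest linear sequence: 10 steps (steps 4, 5, 7, 8, 9, 10, 11, 12, 13, 14 from 8; the branch from 1 through steps 1, 2, 3 and 8–14 is equally long).

**Step 14 (key step).**
- The released diene may shift a hydrogen from the cis methyl group to the methylene terminus faster than it cyclises, because the dienophile is unactivated and closing a twelve-membered ring costs entropy.
- Dimerisation through the exocyclic enone is the bimolecular competitor.
- The wrong pairing of termini can compete, since the tether attaches equally to both inner diene carbons.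
- Facial selectivity rests on a stereocentre five atoms away and may be low.

Fallback: the cycloaddition is moved ahead of the ring switch. Setting out from 21, sulfur is oxidised with (NH4)6Mo7O24·4H2O and H2O2 to the sulfone butenolide F1. Thermolysis under the conditions of step 14 should give the macrocyclic ylidenebutenolide F2. In F1 the chain reaches the isopropylidene-bearing diene carbon directly and the other diene carbon only through the lactone O–C(=O) link, so the two modes of closure are no longer equivalent and the shorter bridge is the wanted one; the diene is also less electron-poor. NaOMe in MeOH then effects the ring switch on F2 to deacetyl cespitularin K F3, and Ac2O in pyridine returns the route to 28.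

**Step 11.**
After lactone opening the dienolate may lose the carbinol oxygen by vinylogous β-elimination, methoxide may add to the enedione, or the product may be reprotonated at the remote alkene carbon so that the double bond moves into conjugation. All arise because C–C bond formation is left to an equilibrating alkoxide medium.

Fallback: the two events are separated. From 21, K2CO3 in MeOH at 0 °C opens the lactone to the keto ester F4, which is isolated. Kinetic Claisen closure with LiN(SiMe3)2 in THF at −78 °C and a cold acid quench then rejoins the route at 23.

**Step 13.**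
Oxidation may stall at the hindered sulfoxide, or it may spill over to epoxidation of the 1,1-disubstituted alkene when forced.

Fallback: only one oxygen is installed. From 24, NaIO4 in aqueous MeOH at 0 °C gives sulfoxide 25, which is isolated. Heating 25 in toluene at about 110 °C under an argon sweep releases the same diene by cheletropic loss of sulfur monoxide, and the route is rejoined at 27 and so at 28.

**Step 7.**
Enantioselectivity, or its sense, may fall short with a 2-alkyl-substituted allylboronate and a small linear enynal, because the catalyst pocket then discriminates the faces less well.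

Fallback: the stereocentre is set by reduction. From 16 and 14 the uncatalysed allylboration at rt gives the racemic alcohol F5. Dess–Martin periodinane with NaHCO3 gives the ketone F6. Corey–Bakshi–Shibata reduction with (R)-1-methyl-3,3-diphenyltetrahydro-1H,3H-pyrrolo[1,2-c][1,3,2]oxazaborole and catecholborane in toluene at −78 °C, with the alkenyl group as the large substituent and a borane that leaves the terminal alkenes alone, should give 18.

**Step 12.**
The acidic ring B CH may be acylated on oxygen or carbon, or, once the acetate is in place, deprotonation may trigger 1,4-elimination of acetic acid along the dione–alkene–carbinol array.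

Fallback: the acetate is introduced on the macrocycle, where the ring holds the alkene out of conjugation with the dione enolate. From 23, sulfur is oxidised as in step 13 to the hydroxy sulfone F7. Thermolysis as in step 14 should give deacetyl cespitularin K F3, and acetylation with Ac2O in pyridine returns to 28.

## Further compounds

F1 | step 14 | (3Z)-3-[(2E,4S)-4-hydroxy-2-methyl-6-methylidenedeca-2,9-dien-1-ylidene]-4,4-dimethyl-4,6-dihydro-1H,3H-thieno[3,4-c]furan-1-one 5,5-dioxide | O=C1O/C(=C\C(C)=C\[C@@H](O)CC(=C)CCC=C)C2=C1CS(=O)(=O)C2(C)C
F2 | step 14 | macrocyclic ylidenebutenolide with free hydroxyl (ring A fused to the butenolide, twelve-membered ring C closed) | C=C1CC[C@@H]2CCC3=C(/C(OC3=O)=C/C(C)=C/[C@@H](O)C1)C2(C)C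
F3 | step 14 | deacetyl cespitularin K | C=C1CC[C@@H]2CCC3=C(C(=O)[C@H](C3=O)/C(C)=C/[C@@H](O)C1)C2(C)C
F4 | step 11 | methyl 4-[(3E,5S)-5-hydroxy-3-methyl-7-methylideneundeca-3,10-dienoyl]-5,5-dimethyl-2,5-dihydrothiophene-3-carboxylate | COC(=O)C1=C(C(=O)C/C(C)=C/[C@@H](O)CC(=C)CCC=C)C(C)(C)SC1
F0 | step 13 | none | none
F5 | step 7 | racemic (3E)-3-methyl-7-methylideneundeca-3,10-dien-1-yn-5-ol | C#C/C(C)=C/C(O)CC(=C)CCC=C
F6 | step 7 | (3E)-3-methyl-7-methylideneundeca-3,10-dien-1-yn-5-one | C#C/C(C)=C/C(=O)CC(=C)CCC=C
F7 | step 12 | 5-[(2E,4S)-4-hydroxy-6-methylidenedeca-2,9-dien-2-yl]-1,1-dimethyl-1H-cyclopenta[c]thiophene-4,6(3H,5H)-dione 2,2-dioxide | C=CCCC(=C)C[C@H](O)/C=C(C)/[C@H]1C(=O)C2=C(C1=O)C(C)(C)S(=O)(=O)C2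
A1 | alternative 1 | seco 2-alkenyl bicyclic enedione carbinol with vinyl group on ring A and 2-bromoallyl terminus | C=C[C@@H]1CCC2=C(C(=O)[C@H](C2=O)/C(C)=C/[C@@H](O)CC(Br)=C)C1(C)C
A2 | alternative 1 | ring-A-fused 4-hydroxycyclobutenone with alkenyl trans-epoxide side chain (ring carbinol configuration left open, it is lost in the step) | C=C[C@@H]1CCC2=C(C(=O)C2(O)/C=C(\C)[C@@H]3O[C@H]3CC(Br)=C)C1(C)C
A3 | alternative 2 | isoxazoline-bridged macrocyclic ylidenebutenolide | N1=C2CC[C@@H]3CCC4=C(/C(OC4=O)=C/C(C)=C/[C@H](C2)O1)C3(C)C
A4 | alternative 2 | ring-A-fused ylidenebutenolide with 3-nitropropyl chain and triene side chain | [O-][N+](=O)CCC[C@@H]1CCC2=C(/C(OC2=O)=C/C(C)=C/C=C)C1(C)C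
A5 | alternative 2 | nitrile oxide derived from A4 | [O-][N+]#CCC[C@@H]1CCC2=C(/C(OC2=O)=C/C(C)=C/C=C)C1(C)C
A6 | alternative 3 | deacetyl cespitularin K tert-butyldimethylsilyl ether | C=C1CC[C@@H]2CCC3=C(C(=O)[C@H](C3=O)/C(C)=C/[C@@H](O[Si](C)(C)C(C)(C)C)C1)C2(C)C
A7 | alternative 3 | macrocyclic ylidenebutenolide tert-butyldimethylsilyl ether | C=C1CC[C@@H]2CCC3=C(/C(OC3=O)=C/C(C)=C/[C@@H](O[Si](C)(C)C(C)(C)C)C1)C2(C)C
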